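**Plan**
Locants: ring A (oxepane) is O1, C2 (CMe2), C3 (CHOH), C4, C5, C6 (C–CH3), C7 (O–CH); ring B is C6–C7–C8–C9–C10–C11 (C10 tertiary carbinol, C11 the CH); C12–C13 is the linker to ring C.
Cuts, in retrosynthetic order: the side-chain CH=CH bond (cross-metathesis), C13–ring C (sp3–sp2 coupling), C10–C11 (ring B), O1–C2 (ring A), C6–C7 (allylboration).
Forward: the C7–C10 ketal aldehyde and a neryl boronate are joined; ring A closes by epoxide opening; ring B closes in the key step; ring C, made separately from 2-methylcyclohexane-1,3-dione, is attached; the side chain is completed last.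
Stereochemistry: C6/C7 come from the Z boronate plus a chiral phosphoric acid, C3 from a Shi epoxidation, and C10/C11 from the chair of the key step templated by C6/C7. The ring C carbinol and quaternary carbon come from a CBS desymmetrisation, and the side-chain E alkene from metathesis.
Enabling feature: in ring B the carbinol C10 is directly bonded to C11, the ring CH bearing the C12–C13 linker. A C10 methyl ketone and an allylsilane whose γ-carbon is C11 therefore close ring B and leave C12=C13 as the vinyl handle for ring C.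

Key step: step 10

Remark: neryl acetate of high Z purity is assumed, since any E isomer would be carried through as the C6 epimer.
Remark: the sense of induction of (S)-TRIP and of the (S)-CBS catalyst is taken from the accepted transition-state models; if either is reversed in this substrate, the antipodal catalyst is used.

Step 1
Reactants: 1 ethyl levulinate
Product: 2 ethyl 3-(2-methyl-1,3-dioxolan-2-yl)propanoate
Conditions: ethylene glycol, p-TsOH (cat.), toluene, reflux, Dean–Stark
Reagents that add atoms: ethylene glycol, OCCO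
Why: Acid-catalysed ketalisation with azeotropic removal of water masks the ketone that must stay latent until ring B is closed.

Step 2
Reactants: 2 ketal ester
Product: 3 3-(2-methyl-1,3-dioxolan-2-yl)propanal
Conditions: iBu2AlH, CH2Cl2, −78 °C; aq. KNaC4H4O6 work-up
Reagents that add atoms: none
Why: Partial ester reduction with iBu2AlH at −78 °C stops at the aldehyde because the tetrahedral aluminium hemiacetal persists until work-up.

Step 3
Reactants: 4 neryl acetate
Product: 5 neryl pinacolboronate, 2-[(2Z)-3,7-dimethylocta-2,6-dien-1-yl]-4,4,5,5-tetramethyl-1,3,2-dioxaborolane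
Conditions: B2pin2, Ni(cod)2 (bis(1,5-cyclooctadiene)nickel, 5 mol%), PCy3 (10 mol%), EtOAc, 60 °C
Reagents that add atoms: bis(pinacolato)diboron, CC1(C)OB(OC1(C)C)B1OC(C)(C)C(C)(C)O1
Why: Miyaura-type borylation of the allylic acetate with a zerovalent nickel catalyst should give the linear allylboronate with retention of the Z geometry, which later fixes the relative configuration of C6 and C7.

Step 4
Reactants: 3 ketal aldehyde; 5 neryl pinacolboronate
Product: 6 (3R,4R)-4-ethenyl-4,8-dimethyl-1-(2-methyl-1,3-dioxolan-2-yl)non-7-en-3-ol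
Conditions: (S)-TRIP [(S)-3,3'-bis(2,4,6-triisopropylphenyl)-1,1'-binaphthyl-2,2'-diyl hydrogen phosphate, 5 mol%], 4 Å MS, toluene, −30 → 0 °C; aq. NaHCO3
Reagents that add atoms: none
Why: Chiral phosphoric acid-catalysed allylboration through a closed chair Zimmerman–Traxler transition state; the Z boronate places the methyl group anti and the homoprenyl chain syn to the new hydroxyl (C6 R relative to C7 R), and the (S)-acid should expose the Si face of the aldehyde, setting C7 as R.

Step 5
Reactants: 6 homoallylic alcohol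
Product: 7 (3R,4R)-6-[(2R)-3,3-dimethyloxiran-2-yl]-4-ethenyl-4-methyl-1-(2-methyl-1,3-dioxolan-2-yl)hexan-3-ol
Conditions: D-fructose-derived Shi ketone (0.3 equiv), Oxone (2KHSO5·KHSO4·K2SO4), K2CO3, Bu4NHSO4, MeCN/CH2(OMe)2, aq. Na2B4O7–Na2EDTA buffer, 0 °C
Reagents that add atoms: potassium peroxymonosulfate (active component of Oxone), [K+].[O-]S(=O)(=O)OO
Why: Shi asymmetric epoxidation (spiro dioxirane transition state) attacks only the electron-rich trisubstituted alkene and, with the D-fructose-derived ketone, should give the (R)-epoxide whose CH carbon becomes C3; the monosubstituted vinyl group is inert.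

Step 6
Reactants: 7 epoxy alcohol
Product: 8 (3R,6R,7R)-6-ethenyl-2,2,6-trimethyl-7-[2-(2-methyl-1,3-dioxolan-2-yl)ethyl]oxepan-3-ol
Conditions: (+)-camphor-10-sulfonic acid (0.1 equiv), CH2Cl2, −20 → 0 °C
Reagents that add atoms: none
Why: Acid-catalysed intramolecular epoxide opening in which the C7 hydroxyl attacks the tertiary epoxide carbon C2, the site that carries most of the positive charge (7-endo-tet, Markovnikov), closing the oxepane while the C3–O bond and hence the C3 configuration stay untouched.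

Step 7
Reactants: 8 oxepanol
Product: 9 (2R,3R,6R)-6-(tert-butyldimethylsilyloxy)-3-ethenyl-3,7,7-trimethyl-2-[2-(2-methyl-1,3-dioxolan-2-yl)ethyl]oxepane
Conditions: TBSOTf, 2,6-lutidine, CH2Cl2, −78 → 0 °C
Reagents that add atoms: tert-butyldimethylsilyl trifluoromethanesulfonate, CC(C)(C)[Si](C)(C)OS(=O)(=O)C(F)(F)F
Why: Silyl triflate silylation of the hindered secondary alcohol gives a TBS ether that keeps the C3 oxygen away from TiCl4 and survives to the last step.

Step 8
Reactants: 9 silyl ether ketal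
Product: 10 4-[(2R,3R,6R)-6-(tert-butyldimethylsilyloxy)-3-ethenyl-3,7,7-trimethyloxepan-2-yl]butan-2-one
Conditions: PPTS, acetone/H2O (10:1), 50 °C
Reagents that add atoms: water, O
Why: Mild acid-catalysed ketal hydrolysis releases the C10 methyl ketone before the acid-sensitive allylsilane is installed, and the hindered secondary TBS ether tolerates PPTS.

Step 9
Reactants: 10 vinyl ketone
Product: 11 4-{(2R,3R,6R)-6-(tert-butyldimethylsilyloxy)-3,7,7-trimethyl-3-[(1E)-3-(trimethylsilyl)prop-1-en-1-yl]oxepan-2-yl}butan-2-one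
Conditions: allyltrimethylsilane (10 equiv), second-generation Hoveyda–Grubbs catalyst [RuCl2(H2IMes)(=CH-C6H4-2-OiPr), 10 mol%], CH2Cl2, 40 °C
Reagents that add atoms: allyltrimethylsilane, C=CC[Si](C)(C)C
Why: Olefin cross-metathesis between the vinyl group on the quaternary carbon, which cannot homodimerise, and excess allyltrimethylsilane should give the allylsilane with E geometry, enforced by the bulky C6 substituent and required for the chair of the next step.

Step 10
Reactants: 11 allylsilane ketone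
Product: 12 (3R,5aR,6R,7S,9aR)-3-(tert-butyldimethylsilyloxy)-6-ethenyl-2,2,5a,7-tetramethyldecahydro-1-benzoxepin-7-ol
Conditions: TiCl4 (1.1 equiv), CH2Cl2, −78 °C; aq. NaHCO3
Reagents that add atoms: none
Why: TiCl4 binds the C10 ketone oxygen, the γ-carbon C11 of the allylsilane attacks the activated carbonyl carbon to form the C10–C11 bond, and the β-silyl cation loses the trimethylsilyl group to chloride, leaving the C12=C13 vinyl group (intramolecular Hosomi–Sakurai allylation, precedented by Lewis acid cyclisations of allylsilane-tethered ketones to 2-vinylcyclohexanols). Ring B closes 6-exo-trig at the carbonyl, with the allylsilane double bond also exocyclic to the forming ring, through a chair-like transition state. Because the two reacting arms sit trans on C6 and C7 of the oxepane, both ring A bonds are equatorial on the nascent chair, so the fusion is trans and the C6 methyl is axial. C11 is controlled by the E-allylsilane, which keeps C12 pseudo-equatorial, anti to the C6–C7 bond. C10 is controlled by the axial C6 methyl: the ketone methyl takes the equatorial site to avoid a methyl–methyl 1,3-diaxial contact, so the titanium-bound oxygen is axial and the hydroxyl ends up syn to the C6 methyl (C10 S) and cis to the equatorial vinyl group (C11 R). The step needs ketone activation without protodesilylation or loss of the silyl ether, which the aprotic Lewis acid, the low temperature and the absence of any free hydroxyl should secure.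

Step 11
Reactants: 13 2-methylcyclohexane-1,3-dione
Product: 14 2-methyl-2-(prop-2-en-1-yl)cyclohexane-1,3-dione
Conditions: allyl methyl carbonate, Pd(PPh3)4 (2 mol%), THF, rt
Reagents that add atoms: allyl methyl carbonate, C=CCOC(=O)OC
Why: Tsuji–Trost C-allylation under neutral conditions (the methoxide released from the carbonate deprotonates the dione) builds the prochiral quaternary carbon of ring C.

Step 12
Reactants: 14 allyl dione
Product: 15 (2R,3R)-3-hydroxy-2-methyl-2-(prop-2-en-1-yl)cyclohexan-1-one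
Conditions: (S)-2-methyl-CBS-oxazaborolidine (0.2 equiv), catecholborane (1.1 equiv), toluene, −78 → −40 °C; aq. NaHCO3
Reagents that add atoms: none
Why: Corey–Bakshi–Shibata reduction desymmetrises the dione: the (S)-oxazaborolidine should deliver hydride to give the 3R carbinol, and the preference for attack anti to the larger allyl group selects the carbonyl that makes the quaternary carbon 2R (hydroxyl cis to allyl).

Step 13
Reactants: 15 hydroxy ketone
Product: 16 (2R,3R)-3-(tert-butyldimethylsilyloxy)-2-methyl-2-(prop-2-en-1-yl)cyclohexan-1-one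
Conditions: TBSOTf, 2,6-lutidine, CH2Cl2, −78 °C
Reagents that add atoms: tert-butyldimethylsilyl trifluoromethanesulfonate, CC(C)(C)[Si](C)(C)OS(=O)(=O)C(F)(F)F
Why: Low-temperature silylation protects the carbinol before enolate chemistry; at −78 °C the hydroxyl reacts much faster than the ketone enolises.

Step 14
Reactants: 16 silyloxy ketone
Product: 18 (2R,3R)-3-(tert-butyldimethylsilyloxy)-2,6-dimethyl-2-(prop-2-en-1-yl)cyclohexan-1-one (C6 epimers), via lithium enolate 17 (not isolated)
Conditions: LiN(iPr)2, THF, −78 °C; MeI, DMPU, −78 → −20 °C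
Reagents that add atoms: iodomethane, CI
Why: Enolate alkylation is regiospecific because only C6 carries α-hydrogens (C2 is quaternary); the configuration of the new centre is irrelevant since it becomes sp2 in the next step.

Step 15
Reactants: 18 dimethyl ketone
Product: 20 (5R,6R)-5-(tert-butyldimethylsilyloxy)-2,6-dimethyl-6-(prop-2-en-1-yl)cyclohex-1-en-1-yl trifluoromethanesulfonate, via potassium enolate 19 (not isolated)
Conditions: KN(SiMe3)2, THF, −78 °C; PhNTf2, −78 → 0 °C
Reagents that add atoms: N-phenylbis(trifluoromethanesulfonimide), O=S(=O)(N(c1ccccc1)S(=O)(=O)C(F)(F)F)C(F)(F)F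
Why: Deprotonation at the only enolisable position and O-triflation of the potassium enolate gives the tetrasubstituted enol triflate, with the methyl-bearing alkene carbon remote from the quaternary centre as in the target.

Step 16
Reactants: 12 vinyl bicyclic alcohol; 20 ring C enol triflate
Product: 22 (3R,5aR,6R,7S,9aR)-3-(tert-butyldimethylsilyloxy)-6-{2-[(5R,6S)-5-(tert-butyldimethylsilyloxy)-2,6-dimethyl-6-(prop-2-en-1-yl)cyclohex-1-en-1-yl]ethyl}-2,2,5a,7-tetramethyldecahydro-1-benzoxepin-7-ol, via B-alkyl-9-BBN adduct 21 (not isolated)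
Conditions: 9-BBN dimer (1.5 equiv), THF, 0 → 50 °C; then 3 M aq. Cs2CO3, 20, PdCl2(dppf) (10 mol%), AsPh3 (10 mol%), DMF, 50 °C
Reagents that add atoms: none
Why: Anti-Markovnikov hydroboration of the terminal vinyl group with 9-BBN followed by B-alkyl Suzuki–Miyaura coupling (AsPh3-assisted, as used for hindered cycloalkenyl triflates) joins C13 to ring C; the aqueous base destroys excess 9-BBN before the allyl-bearing triflate is added.

Step 17
Reactants: 22 coupled allyl compound
Product: 23 (3R,5aR,6R,7S,9aR)-3-(tert-butyldimethylsilyloxy)-6-{2-[(5R,6S)-5-(tert-butyldimethylsilyloxy)-6-[(2E)-4-hydroxy-4-methylpent-2-en-1-yl]-2,6-dimethylcyclohex-1-en-1-yl]ethyl}-2,2,5a,7-tetramethyldecahydro-1-benzoxepin-7-ol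
Conditions: 2-methylbut-3-en-2-ol (10 equiv), second-generation Hoveyda–Grubbs catalyst [RuCl2(H2IMes)(=CH-C6H4-2-OiPr), 10 mol%], CH2Cl2, 40 °C
Reagents that add atoms: 2-methylbut-3-en-2-ol, C=CC(C)(C)O
Why: Cross-metathesis of the terminal allyl group with an excess of a tertiary allylic alcohol that does not homodimerise should give the E-configured side chain, while the tetrasubstituted ring alkene is inert to the ruthenium carbene.

Step 18
Reactants: 23 bis-silyl ether
Product: 24 target
Conditions: Bu4NF (excess), THF, 60 °C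
Reagents that add atoms: none
Why: Fluoride-mediated desilylation removes both hindered secondary TBS ethers under non-acidic conditions that spare the tertiary allylic alcohol.

**Compound list**
1 | ethyl levulinate | CCOC(=O)CCC(C)=O | starting material
2 | ethyl 3-(2-methyl-1,3-dioxolan-2-yl)propanoate | CCOC(=O)CCC1(C)OCCO1 | intermediate
3 | 3-(2-methyl-1,3-dioxolan-2-yl)propanal | O=CCCC1(C)OCCO1 | intermediate
4 | neryl acetate, (2Z)-3,7-dimethylocta-2,6-dien-1-yl acetate | CC(C)=CCC/C(C)=C\COC(C)=O | starting material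
5 | neryl pinacolboronate, 2-[(2Z)-3,7-dimethylocta-2,6-dien-1-yl]-4,4,5,5-tetramethyl-1,3,2-dioxaborolane | CC(C)=CCC/C(C)=C\CB1OC(C)(C)C(C)(C)O1 | intermediate
6 | (3R,4R)-4-ethenyl-4,8-dimethyl-1-(2-methyl-1,3-dioxolan-2-yl)non-7-en-3-ol | C=C[C@@](C)(CCC=C(C)C)[C@H](O)CCC1(C)OCCO1 | intermediate
7 | (3R,4R)-6-[(2R)-3,3-dimethyloxiran-2-yl]-4-ethenyl-4-methyl-1-(2-methyl-1,3-dioxolan-2-yl)hexan-3-ol | C=C[C@@](C)(CC[C@H]1OC1(C)C)[C@H](O)CCC2(C)OCCO2 | intermediate
8 | (3R,6R,7R)-6-ethenyl-2,2,6-trimethyl-7-[2-(2-methyl-1,3-dioxolan-2-yl)ethyl]oxepan-3-ol | C=C[C@@]1(C)CC[C@@H](O)C(C)(C)O[C@@H]1CCC2(C)OCCO2 | intermediate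
9 | (2R,3R,6R)-6-(tert-butyldimethylsilyloxy)-3-ethenyl-3,7,7-trimethyl-2-[2-(2-methyl-1,3-dioxolan-2-yl)ethyl]oxepane | C=C[C@@]1(C)CC[C@@H](O[Si](C)(C)C(C)(C)C)C(C)(C)O[C@@H]1CCC2(C)OCCO2 | intermediate
10 | 4-[(2R,3R,6R)-6-(tert-butyldimethylsilyloxy)-3-ethenyl-3,7,7-trimethyloxepan-2-yl]butan-2-one | C=C[C@@]1(C)CC[C@@H](O[Si](C)(C)C(C)(C)C)C(C)(C)O[C@@H]1CCC(C)=O | intermediate
11 | 4-{(2R,3R,6R)-6-(tert-butyldimethylsilyloxy)-3,7,7-trimethyl-3-[(1E)-3-(trimethylsilyl)prop-1-en-1-yl]oxepan-2-yl}butan-2-one (key-step precursor) | C[Si](C)(C)C/C=C/[C@@]1(C)CC[C@@H](O[Si](C)(C)C(C)(C)C)C(C)(C)O[C@@H]1CCC(C)=O | intermediate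
12 | (3R,5aR,6R,7S,9aR)-3-(tert-butyldimethylsilyloxy)-6-ethenyl-2,2,5a,7-tetramethyldecahydro-1-benzoxepin-7-ol (key-step product, rings A and B) | C=C[C@@H]1[C@@]2(C)CC[C@@H](O[Si](C)(C)C(C)(C)C)C(C)(C)O[C@@H]2CC[C@]1(C)O | intermediate
13 | 2-methylcyclohexane-1,3-dione | CC1C(=O)CCCC1=O | starting material
14 | 2-methyl-2-(prop-2-en-1-yl)cyclohexane-1,3-dione | C=CCC1(C)C(=O)CCCC1=O | intermediate
15 | (2R,3R)-3-hydroxy-2-methyl-2-(prop-2-en-1-yl)cyclohexan-1-one | O=C1CCC[C@@H](O)[C@@]1(C)CC=C | intermediate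
16 | (2R,3R)-3-(tert-butyldimethylsilyloxy)-2-methyl-2-(prop-2-en-1-yl)cyclohexan-1-one | O=C1CCC[C@@H](O[Si](C)(C)C(C)(C)C)[C@@]1(C)CC=C | intermediate
17 | lithium (5R,6R)-5-(tert-butyldimethylsilyloxy)-6-methyl-6-(prop-2-en-1-yl)cyclohex-1-en-1-olate | [Li+].[O-]C1=CCC[C@@H](O[Si](C)(C)C(C)(C)C)[C@@]1(C)CC=C | intermediate
18 | (2R,3R)-3-(tert-butyldimethylsilyloxy)-2,6-dimethyl-2-(prop-2-en-1-yl)cyclohexan-1-one, C6 epimers | O=C1C(C)CC[C@@H](O[Si](C)(C)C(C)(C)C)[C@@]1(C)CC=C | intermediate
19 | potassium (5R,6R)-5-(tert-butyldimethylsilyloxy)-2,6-dimethyl-6-(prop-2-en-1-yl)cyclohex-1-en-1-olate | [K+].[O-]C1=C(C)CC[C@@H](O[Si](C)(C)C(C)(C)C)[C@@]1(C)CC=C | intermediate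
20 | (5R,6R)-5-(tert-butyldimethylsilyloxy)-2,6-dimethyl-6-(prop-2-en-1-yl)cyclohex-1-en-1-yl trifluoromethanesulfonate | O=S(=O)(OC1=C(C)CC[C@@H](O[Si](C)(C)C(C)(C)C)[C@@]1(C)CC=C)C(F)(F)F | intermediate
21 | (3R,5aR,6R,7S,9aR)-6-[2-(9-borabicyclo[3.3.1]nonan-9-yl)ethyl]-3-(tert-butyldimethylsilyloxy)-2,2,5a,7-tetramethyldecahydro-1-benzoxepin-7-ol | C1CCC2CCCC1B2CC[C@@H]1[C@@]2(C)CC[C@@H](O[Si](C)(C)C(C)(C)C)C(C)(C)O[C@@H]2CC[C@]1(C)O | intermediate
22 | (3R,5aR,6R,7S,9aR)-3-(tert-butyldimethylsilyloxy)-6-{2-[(5R,6S)-5-(tert-butyldimethylsilyloxy)-2,6-dimethyl-6-(prop-2-en-1-yl)cyclohex-1-en-1-yl]ethyl}-2,2,5a,7-tetramethyldecahydro-1-benzoxepin-7-ol | CC1=C(CC[C@@H]2[C@@]3(C)CC[C@@H](O[Si](C)(C)C(C)(C)C)C(C)(C)O[C@@H]3CC[C@]2(C)O)[C@](C)(CC=C)[C@H](O[Si](C)(C)C(C)(C)C)CC1 | intermediate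
23 | (3R,5aR,6R,7S,9aR)-3-(tert-butyldimethylsilyloxy)-6-{2-[(5R,6S)-5-(tert-butyldimethylsilyloxy)-6-[(2E)-4-hydroxy-4-methylpent-2-en-1-yl]-2,6-dimethylcyclohex-1-en-1-yl]ethyl}-2,2,5a,7-tetramethyldecahydro-1-benzoxepin-7-ol | CC1=C(CC[C@@H]2[C@@]3(C)CC[C@@H](O[Si](C)(C)C(C)(C)C)C(C)(C)O[C@@H]3CC[C@]2(C)O)[C@](C)(C/C=C/C(C)(C)O)[C@H](O[Si](C)(C)C(C)(C)C)CC1 | intermediate
24 | (3R,5aR,6R,7S,9aR)-6-{2-[(5R,6S)-5-hydroxy-6-[(2E)-4-hydroxy-4-methylpent-2-en-1-yl]-2,6-dimethylcyclohex-1-en-1-yl]ethyl}-2,2,5a,7-tetramethyldecahydro-1-benzoxepine-3,7-diol | CC1=C(CC[C@@H]2[C@@]3(C)CC[C@@H](O)C(C)(C)O[C@@H]3CC[C@]2(C)O)[C@](C)(C/C=C/C(C)(C)O)[C@H](O)CC1 | target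

**Step count and risks**
Total: 18 steps. Longest linear sequence: 12 steps (steps 1, 2, 4–10, 16–18, from ethyl levulinate); the ring C branch (steps 11–15) and step 3 are convergent.

Step 10 (key step). Facial selectivity at the C10 carbonyl may erode, because the titanium-bound oxygen competes with the methyl group for the equatorial site of the chair, and protodesilylation of the allylsilane may compete with ring closure. The fallback keeps the C10–C11 disconnection but closes the ring at the aldehyde oxidation level and sets C10 afterwards. It sets out from 10. A haloform reaction (Br2, NaOH, dioxane/H2O, 0 °C) degrades the methyl ketone to 3-[(2R,3R,6R)-6-(tert-butyldimethylsilyloxy)-3-ethenyl-3,7,7-trimethyloxepan-2-yl]propanoic acid F1. Esterification (MeI, K2CO3, DMF) gives the methyl ester F2, and iBu2AlH at −78 °C gives the propanal F3. Cross-metathesis with allyltrimethylsilane as in step 9 gives the (E)-allylsilane aldehyde F4. SnCl4 in CH2Cl2 at −78 °C closes ring B to the secondary alcohol (3R,5aR,6R,9aR)-3-(tert-butyldimethylsilyloxy)-6-ethenyl-2,2,5a-trimethyldecahydro-1-benzoxepin-7-ol F5, for which either C7 epimer serves. Dess–Martin oxidation gives the ketone (3R,5aR,6R,9aR)-3-(tert-butyldimethylsilyloxy)-6-ethenyl-2,2,5a-trimethyloctahydro-1-benzoxepin-7(2H)-one F6. MeMgBr with CeCl3 in THF at −78 °C should then add along the equatorial trajectory, since the axial one is blocked by the axial C6 methyl as in 3,3,5-trimethylcyclohexanone, giving the axial carbinol. The fallback comes back to the route at 12.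

Step 6. Regioselectivity of the epoxide opening may fail: the hydroxyl can attack the secondary epoxide carbon C3 (6-exo) to give a tetrahydropyran, and acid-induced ketal exchange with the C7 hydroxyl may slow the desired path. The fallback removes the regiochemical choice by making C2 the only electrophilic carbon. It sets out from 7. Base-mediated epoxide-to-allylic-alcohol isomerisation (diethylaluminium 2,2,6,6-tetramethylpiperidide, toluene, 0 °C) gives (3R,4R,7R)-4-ethenyl-4,8-dimethyl-1-(2-methyl-1,3-dioxolan-2-yl)non-8-ene-3,7-diol F7. Intramolecular Markovnikov alkoxymercuration of the 1,1-disubstituted alkene (Hg(OCOCF3)2, CH2Cl2, 0 °C) puts the C7 oxygen on the tertiary carbon and gives the oxepanylmethylmercury trifluoroacetate F8. Reduction in the same flask with NaBH4 in aqueous NaOH converts the CH2–Hg group into the second C2 methyl. The fallback comes back to the route at 8.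

Step 9. The ruthenium carbene may fail to engage the vinyl group on the quaternary carbon C6, so that allyltrimethylsilane only homodimerises, or double-bond migration may give a vinylsilane. The fallback builds the E-allylsilane by olefination and cross-coupling instead of metathesis. It sets out from 9. Ozonolysis (O3, CH2Cl2, −78 °C) gives the secondary ozonide F9, which PPh3 reduces to the aldehyde (2R,3S,6R)-6-(tert-butyldimethylsilyloxy)-3,7,7-trimethyl-2-[2-(2-methyl-1,3-dioxolan-2-yl)ethyl]oxepane-3-carbaldehyde F10. Takai olefination (CrCl2, CHI3, THF, 0 °C → rt) gives the (E)-vinyl iodide F11. Kumada coupling with Me3SiCH2MgCl and Pd(PPh3)4 in THF gives the (E)-allylsilane ketal F12, with retention of the alkene geometry. PPTS in acetone/H2O then removes the ketal, and the fallback comes back to the route at 11.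

**Further compounds**
F1 | step 10 | 3-[(2R,3R,6R)-6-(tert-butyldimethylsilyloxy)-3-ethenyl-3,7,7-trimethyloxepan-2-yl]propanoic acid | C=C[C@@]1(C)CC[C@@H](O[Si](C)(C)C(C)(C)C)C(C)(C)O[C@@H]1CCC(=O)O
F2 | step 10 | methyl 3-[(2R,3R,6R)-6-(tert-butyldimethylsilyloxy)-3-ethenyl-3,7,7-trimethyloxepan-2-yl]propanoate | C=C[C@@]1(C)CC[C@@H](O[Si](C)(C)C(C)(C)C)C(C)(C)O[C@@H]1CCC(=O)OC
F3 | step 10 | 3-[(2R,3R,6R)-6-(tert-butyldimethylsilyloxy)-3-ethenyl-3,7,7-trimethyloxepan-2-yl]propanal | C=C[C@@]1(C)CC[C@@H](O[Si](C)(C)C(C)(C)C)C(C)(C)O[C@@H]1CCC=O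
F4 | step 10 | 3-{(2R,3R,6R)-6-(tert-butyldimethylsilyloxy)-3,7,7-trimethyl-3-[(1E)-3-(trimethylsilyl)prop-1-en-1-yl]oxepan-2-yl}propanal | C[Si](C)(C)C/C=C/[C@@]1(C)CC[C@@H](O[Si](C)(C)C(C)(C)C)C(C)(C)O[C@@H]1CCC=O
F5 | step 10 | (3R,5aR,6R,9aR)-3-(tert-butyldimethylsilyloxy)-6-ethenyl-2,2,5a-trimethyldecahydro-1-benzoxepin-7-ol, C7 epimers | C=C[C@@H]1[C@@]2(C)CC[C@@H](O[Si](C)(C)C(C)(C)C)C(C)(C)O[C@@H]2CCC1O
F6 | step 10 | (3R,5aR,6R,9aR)-3-(tert-butyldimethylsilyloxy)-6-ethenyl-2,2,5a-trimethyloctahydro-1-benzoxepin-7(2H)-one | C=C[C@@H]1[C@@]2(C)CC[C@@H](O[Si](C)(C)C(C)(C)C)C(C)(C)O[C@@H]2CCC1=O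
F7 | step 6 | (3R,4R,7R)-4-ethenyl-4,8-dimethyl-1-(2-methyl-1,3-dioxolan-2-yl)non-8-ene-3,7-diol | C=C[C@@](C)(CC[C@@H](O)C(C)=C)[C@H](O)CCC1(C)OCCO1
F8 | step 6 | {[(3R,6R,7R)-6-ethenyl-3-hydroxy-2,6-dimethyl-7-[2-(2-methyl-1,3-dioxolan-2-yl)ethyl]oxepan-2-yl]methyl}mercury trifluoroacetate, C2 epimers | C=C[C@@]1(C)CC[C@@H](O)C(C)(C[Hg]OC(=O)C(F)(F)F)O[C@@H]1CCC2(C)OCCO2
F9 | step 9 | secondary ozonide of 9 (1,2,4-trioxolan-3-yl group on C6 in place of the vinyl group) | O1OC(OC1)[C@@]1(C)CC[C@@H](O[Si](C)(C)C(C)(C)C)C(C)(C)O[C@@H]1CCC2(C)OCCO2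
F10 | step 9 | (2R,3S,6R)-6-(tert-butyldimethylsilyloxy)-3,7,7-trimethyl-2-[2-(2-methyl-1,3-dioxolan-2-yl)ethyl]oxepane-3-carbaldehyde | O=C[C@@]1(C)CC[C@@H](O[Si](C)(C)C(C)(C)C)C(C)(C)O[C@@H]1CCC2(C)OCCO2
F11 | step 9 | (2R,3R,6R)-6-(tert-butyldimethylsilyloxy)-3-[(E)-2-iodoethenyl]-3,7,7-trimethyl-2-[2-(2-methyl-1,3-dioxolan-2-yl)ethyl]oxepane | I/C=C/[C@@]1(C)CC[C@@H](O[Si](C)(C)C(C)(C)C)C(C)(C)O[C@@H]1CCC2(C)OCCO2
F12 | step 9 | (2R,3R,6R)-6-(tert-butyldimethylsilyloxy)-3,7,7-trimethyl-2-[2-(2-methyl-1,3-dioxolan-2-yl)ethyl]-3-[(1E)-3-(trimethylsilyl)prop-1-en-1-yl]oxepane | C[Si](C)(C)C/C=C/[C@@]1(C)CC[C@@H](O[Si](C)(C)C(C)(C)C)C(C)(C)O[C@@H]1CCC2(C)OCCO2
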